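**Retrosynthetic overview**
1. Target ⇒ the tertiary-alcohol phthalide; the tertiary acetate goes on last, and the phenol acetate formed alongside is removed in the same pot.
2. Lactone ring ⇒ an open, asperugin-type o-phthalaldehyde already carrying the whole side chain. An internal Cannizzaro hydride shift followed by lactonisation closes it, as in the presumed dialdehyde-to-phthalide biogenesis. It is run late and unprotected, with the regiochemistry left to the phenoxide.
3. Dialdehyde ⇒ 3-hydroxy-4-alkoxy-5-methoxybenzaldehyde by magnesium-templated ortho-formylation.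
4. Aryl ether ⇒ 5-hydroxyvanillin + 11-hydroxy-10,11-dihydrofarnesol (Mitsunobu at the 4-OH); the diol ⇒ (2E,6E)-farnesol by terminal Markovnikov hydration.
5. Ring order: the benzene ring is bought; the lactone is the only ring made, closed in step 4 after the side chain is in place.

Assumption: the target has no stereogenic centre, so "single enantiomer" is taken to mean the single (2E,6E) geometric isomer; both E olefins come unchanged from (2E,6E)-farnesol.

**Step 1**
Reactants: 1 (2E,6E)-farnesol
Product: 3 (2E,6E)-3,7,11-trimethyldodeca-2,6-diene-1,11-diol, via C10 acetoxymercurio diol 2 (not isolated)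
Conditions: Hg(OAc)2 (1.0 equiv), THF/H2O 1:1, 0 °C, 30–60 min; then 3 M NaOH, NaBH4, 0 °C
Reagents that add atoms: water, O (the C11 hydroxyl oxygen)
Why: Brown oxymercuration–demercuration gives Markovnikov hydration without carbocation chemistry, and the terminal isopropylidene alkene is the least hindered and not inductively deactivated (C2=C3 is slowed by the allylic hydroxyl), so with one equivalent of Hg(OAc)2 and recycling of recovered 1 the 10,11-hydrate is the main product; no stereocentre is formed and both E alkenes are untouched.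

**Step 2**
Reactants: 3 (2E,6E)-3,7,11-trimethyldodeca-2,6-diene-1,11-diol; 4 3,4-dihydroxy-5-methoxybenzaldehyde (5-hydroxyvanillin, 1.2 equiv)
Product: 5 3-hydroxy-4-{[(2E,6E)-11-hydroxy-3,7,11-trimethyldodeca-2,6-dien-1-yl]oxy}-5-methoxybenzaldehyde
Conditions: PPh3 (1.3 equiv), diisopropyl azodicarboxylate (1.3 equiv), THF, 0 °C → rt
Reagents that add atoms: none
Why: Mitsunobu etherification activates only the primary allylic hydroxyl (the tertiary one is inert) and the more acidic 4-OH para to the formyl group is the phenol that is deprotonated and alkylated, by SN2 displacement at the primary carbon so the 2E geometry is kept.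

**Step 3**
Reactants: 5 3-hydroxy-4-{[(2E,6E)-11-hydroxy-3,7,11-trimethyldodeca-2,6-dien-1-yl]oxy}-5-methoxybenzaldehyde
Product: 7 3-hydroxy-4-{[(2E,6E)-11-hydroxy-3,7,11-trimethyldodeca-2,6-dien-1-yl]oxy}-5-methoxybenzene-1,2-dicarbaldehyde, via hydroxymethyl phenol 6 (not isolated)
Conditions: MgCl2 (anhydrous, 3 equiv), Et3N (6 equiv), (CH2O)n (6 equiv), MeCN, reflux, 4–8 h; then cold 5% aq. citric acid
Reagents that add atoms: paraformaldehyde (formaldehyde), C=O
Why: Casnati–Skattebøl magnesium-mediated ortho-formylation delivers formaldehyde inside the magnesium phenoxide complex to the only free ortho position (C2), and a second formaldehyde oxidises the hydroxymethyl intermediate by hydride transfer; the non-acidic conditions spare the farnesyl-type aryl ether, which Duff or Rieche conditions would not.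

**Step 4**
Reactants: 7 3-hydroxy-4-{[(2E,6E)-11-hydroxy-3,7,11-trimethyldodeca-2,6-dien-1-yl]oxy}-5-methoxybenzene-1,2-dicarbaldehyde
Product: 9 4-hydroxy-5-{[(2E,6E)-11-hydroxy-3,7,11-trimethyldodeca-2,6-dien-1-yl]oxy}-6-methoxy-2-benzofuran-1(3H)-one, via hydroxy acid 8 (not isolated)
Conditions: LiOH·H2O (5 equiv), THF/H2O 1:1 (degassed), rt → 45 °C; then 1 M HCl to pH 2, rt, 1 h
Reagents that add atoms: water (delivered as hydroxide from LiOH·H2O), O — its oxygen becomes one carboxylate oxygen of 8, and one water is lost again on lactonisation, so 7 to 9 is a net isomerisation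
Why: Intramolecular Cannizzaro reaction then acid lactonisation: hydroxide should add to the more electrophilic C1 aldehyde, because the C2 aldehyde is a vinylogous carboxylate of the ortho phenoxide and para methoxy group, and the gem-diolate passes hydride to the lithium-chelated C2 carbonyl, so C1 becomes the lactone carbonyl and C2 the CH2O carbon as in the target; this regiochemistry is reasoned, not precedented on this substrate.

**Step 5**
Reactants: 9 4-hydroxy-5-{[(2E,6E)-11-hydroxy-3,7,11-trimethyldodeca-2,6-dien-1-yl]oxy}-6-methoxy-2-benzofuran-1(3H)-one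
Product: 11 farnesylemefuranone F, (6E,10E)-12-[(4-hydroxy-6-methoxy-1-oxo-1,3-dihydro-2-benzofuran-5-yl)oxy]-2,6,10-trimethyldodeca-6,10-dien-2-yl acetate, via bis-acetate 10 (not isolated)
Conditions: Ac2O (6 equiv), Et3N (8 equiv), 4-(dimethylamino)pyridine (1 equiv), CH2Cl2, rt → 35 °C, 24–48 h; then pyrrolidine (excess), 0 °C, 30 min
Reagents that add atoms: acetic anhydride, CC(=O)OC(C)=O
Why: Steglich-type acylation catalysed by 4-(dimethylamino)pyridine acetylates the tertiary alcohol (and, unavoidably, the phenol), and chemoselective aminolysis then removes only the activated aryl acetate, since the hindered tertiary alkyl acetate and the phthalide do not react with pyrrolidine at 0 °C.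

**Compound list**
1 | (2E,6E)-farnesol, (2E,6E)-3,7,11-trimethyldodeca-2,6,10-trien-1-ol | OC/C=C(\C)CC/C=C(\C)CCC=C(C)C | starting material
2 | C10 acetoxymercurio diol, (2E,6E)-10-(acetoxymercurio)-3,7,11-trimethyldodeca-2,6-diene-1,11-diol (racemic at C10) | OC/C=C(\C)CC/C=C(\C)CCC([Hg]OC(C)=O)C(C)(C)O | intermediate
3 | (2E,6E)-3,7,11-trimethyldodeca-2,6-diene-1,11-diol | OC/C=C(\C)CC/C=C(\C)CCCC(C)(C)O | intermediate
4 | 3,4-dihydroxy-5-methoxybenzaldehyde (5-hydroxyvanillin) | COc1cc(C=O)cc(O)c1O | starting material
5 | 3-hydroxy-4-{[(2E,6E)-11-hydroxy-3,7,11-trimethyldodeca-2,6-dien-1-yl]oxy}-5-methoxybenzaldehyde | COc1cc(C=O)cc(O)c1OC/C=C(\C)CC/C=C(\C)CCCC(C)(C)O | intermediate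
6 | hydroxymethyl phenol, 3-hydroxy-2-(hydroxymethyl)-4-{[(2E,6E)-11-hydroxy-3,7,11-trimethyldodeca-2,6-dien-1-yl]oxy}-5-methoxybenzaldehyde | COc1cc(C=O)c(CO)c(O)c1OC/C=C(\C)CC/C=C(\C)CCCC(C)(C)O | intermediate
7 | 3-hydroxy-4-{[(2E,6E)-11-hydroxy-3,7,11-trimethyldodeca-2,6-dien-1-yl]oxy}-5-methoxybenzene-1,2-dicarbaldehyde | COc1cc(C=O)c(C=O)c(O)c1OC/C=C(\C)CC/C=C(\C)CCCC(C)(C)O | intermediate
8 | hydroxy acid, 3-hydroxy-2-(hydroxymethyl)-4-{[(2E,6E)-11-hydroxy-3,7,11-trimethyldodeca-2,6-dien-1-yl]oxy}-5-methoxybenzoic acid (lithium salt in the flask) | COc1cc(C(=O)O)c(CO)c(O)c1OC/C=C(\C)CC/C=C(\C)CCCC(C)(C)O | intermediate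
9 | 4-hydroxy-5-{[(2E,6E)-11-hydroxy-3,7,11-trimethyldodeca-2,6-dien-1-yl]oxy}-6-methoxy-2-benzofuran-1(3H)-one | COc1cc2c(c(O)c1OC/C=C(\C)CC/C=C(\C)CCCC(C)(C)O)COC2=O | intermediate
10 | bis-acetate, (6E,10E)-12-[(4-acetoxy-6-methoxy-1-oxo-1,3-dihydro-2-benzofuran-5-yl)oxy]-2,6,10-trimethyldodeca-6,10-dien-2-yl acetate | COc1cc2c(c(OC(C)=O)c1OC/C=C(\C)CC/C=C(\C)CCCC(C)(C)OC(C)=O)COC2=O | intermediate
11 | farnesylemefuranone F | COc1cc2c(c(O)c1OC/C=C(\C)CC/C=C(\C)CCCC(C)(C)OC(C)=O)COC2=O | target

**Step count**
Total steps: 5. Longest linear sequence: 5 (1 → 3 → 5 → 7 → 9 → 11); 4 is bought.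

**Three steps most likely to fail**

Step 4 is the largest risk: the hydride may shift the other way and put the carbonyl next to the phenol, or the phenoxide-deactivated acceptor may stall. The fallback fixes the oxidation level of each carbon separately instead of relying on a hydride shift. It sets out from 5: PhB(OH)2, paraformaldehyde and catalytic EtCO2H in toluene at reflux with water removal (Nagata ortho-hydroxymethylation) give the cyclic boronate 8-{[(2E,6E)-11-hydroxy-3,7,11-trimethyldodeca-2,6-dien-1-yl]oxy}-7-methoxy-2-phenyl-4H-1,3,2-benzodioxaborinine-5-carbaldehyde F3. Exchange with propane-1,3-diol releases hydroxymethyl phenol 6, now isolated (in equilibrium with its lactol). Pinnick oxidation of its C1 aldehyde (NaClO2, NaH2PO4, large excess of 2-methyl-2-butene, t-BuOH/H2O) gives hydroxy acid 8, which lactonises on acidification. The fallback rejoins the route at 9, and the lactone carbonyl is then necessarily the original aldehyde carbon.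

Step 3 may be sluggish because the ring already carries a formyl group, and the product may react further in the pot. The fallback formylates before the acid-labile side chain is attached. It sets out from 4: a Duff reaction (hexamethylenetetramine, CF3CO2H, 80 °C; then aq. HCl) is now permissible and should substitute ortho to the 3-OH, as electrophiles do at C2 of isovanillin, giving 3,4-dihydroxy-5-methoxybenzene-1,2-dicarbaldehyde F2. Mitsunobu coupling with 3 (PPh3, diisopropyl azodicarboxylate, THF) then alkylates the 4-OH, because the 3-OH is locked in a hydrogen bond to the C2 formyl group. The fallback rejoins the route at 7.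

Step 1 may give poor site selectivity between the 6,7 and 10,11 alkenes, or over-hydration. The fallback sets out from 1: NBS in THF/H2O at 0 °C (van Tamelen terminal bromohydrin formation, selective for the terminal alkene in aqueous medium) gives (2E,6E)-10-bromo-3,7,11-trimethyldodeca-2,6-diene-1,11-diol F1. Radical debromination (Bu3SnH, azobisisobutyronitrile, benzene, 80 °C) removes the bromine without touching the alkenes. The fallback rejoins the route at 3.

**Further compounds**
F1 | step 1 | (2E,6E)-10-bromo-3,7,11-trimethyldodeca-2,6-diene-1,11-diol (racemic at C10) | OC/C=C(\C)CC/C=C(\C)CCC(Br)C(C)(C)O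
F2 | step 3 | 3,4-dihydroxy-5-methoxybenzene-1,2-dicarbaldehyde | COc1cc(C=O)c(C=O)c(O)c1O
F3 | step 4 | 8-{[(2E,6E)-11-hydroxy-3,7,11-trimethyldodeca-2,6-dien-1-yl]oxy}-7-methoxy-2-phenyl-4H-1,3,2-benzodioxaborinine-5-carbaldehyde | COc1cc(C=O)c2COB(c3ccccc3)Oc2c1OC/C=C(\C)CC/C=C(\C)CCCC(C)(C)O
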